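## Structural features

The target is a 2H-chromen-2-one (benzene ring A fused to pyranone ring B) with a methyl group at C6, a free phenol at C7 and, at C3, a (2S)-2-methyl-2,3-dihydro-4H-pyran-4-one (ring C) bonded through its enol-ether carbon C6′. C3=C4, C6′=C5′ and the C4′ ketone therefore form one vinylogous-ester system. C5, which is peri to C4–H and ortho to the C6 methyl, carries a (2R,3R)-3-hydroxybutan-2-yl chain. Its benzylic carbon Ca and carbinol carbon Cb are adjacent stereocentres (erythro). The third stereocentre, C2′, lies seven bonds from Ca and must be introduced independently. Three points are fragile: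

- Ring C is a β-alkoxy enone. Base or nucleophilic amines can open it by retro-oxa-Michael reaction or attack C6′, and either would erase C2′.
- Ring A is an electron-rich resorcinol, which at the aldehyde oxidation level of C4 tends to lose water towards a quinone methide.
- The Cb hydroxyl can add back to C4.

The real difficulty is the diad on a fully substituted benzene ring at C5, the one position meta to both ring oxygens and so out of reach of electrophilic substitution. The key step uses the following feature. Joining the Cb oxygen to C4 at the carboxyl oxidation level makes that oxygen, Cb, Ca, C5, C4a and C4 a six-membered lactone, a 3,4-dimethylisochroman-1-one. Its dehydro form is a flat, achiral isocoumarin, and suprafacial addition of H2 to the C3=C4 enol-lactone bond (isochromene numbering) gives the cis lactone. A descriptor check confirms the bookkeeping: the cis-(3R,4R) lactone corresponds to the (2R,3R) chain, and (S)-C2′ corresponds to (S)-3-hydroxybutanoate. No structure needs correcting.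

## Logic of the disconnections

**17 to 9 and 15.** The C3=C4 double bond and the O1–C2 lactone bond of ring B are cut. These are the bonds a Knoevenagel condensation with lactonisation makes. The cut separates ring C with its one stereocentre from the arene with the diad, so the route becomes convergent. The forward step must run under buffered amine catalysis mild enough to spare C2′, and the masked aldehyde of 9 must be able to open.

**15 to 13.** The enol-ether bond O1′–C6′ is cut, through hemiketal 14. Ring C becomes a linear δ-hydroxy β-diketone whose hydroxyl and carbonyl are already 1,5-related. The forward cyclodehydration must use acid mild enough that the C–O bond at the stereocentre is never broken.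

**13 to 10 and 11.** The C4–C5 bond of 13 is cut, a Claisen-type acylation. C2′ is then bought from the chiral pool in 11, and the rest of ring C comes from 10 by way of its dianion 12. The demand is an excess of 12, because the free hydroxyl and the acidic product each consume base.

**9 to 8.** Only the oxidation level of C1 changes. The lactone is the form in which the diad is made, so the aldehyde level is reached by partial reduction. The forward step must stop at the lactol in the presence of two free phenols.

**8 to 7.** The two O–benzyl bonds are cut. Benzyl is preferred to methyl as the phenol protecting group for this reason: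

- Benzyl ethers can be removed by neutral hydrogenolysis after the stereocentres exist.
- A BBr3 demethylation could open the lactone at C3 by bromide attack and endanger Cb.

Deprotection is placed before the reduction to 9, because hydrogenation at the lactol stage would be expected to reduce the derived quinone methide.

**7 to 6.** The two hydrogens at C3 and C4 are removed, and no skeletal bond is cut. Two adjacent stereocentres become one planar, achiral enol lactone, so the whole stereochemistry of the diad is postponed to a single catalytic step. The demand is a catalyst that accepts a tetrasubstituted olefin and tells its two faces apart.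

**6 to 4 and 5.** The C4–C4a and O2–C3 bonds are cut, an oxidative annulation. The symmetric alkyne 5 removes any regiochemical question, and 4 has only one ortho C–H. The demand is carboxylate-directed metalation at a C–H flanked by the C5 methyl.

**4 to 3, 2 and 1.** The benzyl ester and ether bonds and the aryl–carboxyl bond are cut. 1 is commercial, and carboxylation ortho to one hydroxyl and para to the other places the carboxyl carbon where C4 of ring B will be. The forward carboxylation must favour that position over the one between the two hydroxyls.

## Other disconnections considered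

**Alternative 1:**

- **Cut.** Ring A itself is broken at C5–C6 and C4a–C8a (coumarin numbering). This gives a two-carbon piece, the ynoate A2 that already carries the silyl-protected diad, and a four-carbon piece, the bis(silyloxy)diene A3.
- **Forward key step.** A thermal Diels–Alder reaction would join the CH(CH3) terminus of A3 to the β-carbon of A2 and the ketene-acetal terminus to the α-carbon. Loss of Me3SiOMe would aromatise the adduct to the resorcylate A1.
- **In favour.** The polarities of the partners match, so all six substituents of ring A should arrive in place in one step. The position meta to both oxygens never has to be functionalised. The diad is made beforehand on an open chain by established aldol or alkylation stereocontrol.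
- **Against here.** The dienophile carries a branched, stereogenic group on its reacting carbon and the diene a substituted terminus, so forcing temperatures must be expected. Ca in A2 is propargylic and acidified through the ester, so isomerisation towards an allenoate could erase it. A2 needs perhaps six to eight steps before the arene exists.
- **Comparison.** In structure the two plans are equal from the lactone stage on, since A1 should lactonise to 8 once its silyl group is removed. In mechanism the alternative is metal-free and rests only on precedented stereochemistry, so on certainty of the diad it is the better plan. The chosen plan is better in starting from a commercial arene and making both stereocentres catalytically in one step. In step economy the chosen plan needs six steps from 1 to 8, and the alternative roughly twice as many.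

**Alternative 2:**

- **Cut.** The single bond C3–C6′ between ring B and ring C.
- **Forward key step.** The stannyl glycal A5, a C1-metalated 4-deoxy-L-rhamnal, would be coupled with the 3-bromocoumarin A6 in a Stille reaction to give A4. The catalyst is Pd(PPh3)4, a zerovalent-palladium source, with CuI.
- **In favour.** Coupling of 1-stannyl glycals with sp2 halides is reliable. C2′ comes from the chiral pool, which is the equal of taking it from 11. The coumarin is complete before ring C is attached, so ring C never meets an amine-catalysed condensation; on that point the alternative is better than the chosen plan.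
- **Against here.** A5 needs a multistep preparation (deoxygenation, silylation, lithiation with t-BuLi, stannylation) and a stoichiometric tin reagent. A4 is an acid-labile enol ether in which the triisopropylsilyl ether must be removed selectively and the allylic alcohol oxidised to the C4′ ketone before the other silyl groups come off. A6 already contains the diad on the pentasubstituted arene, so the alternative presupposes a solution to the hardest problem and replaces only the last step.
- **Comparison.** In structure the bond set is the same apart from C3–C6′, with ring C arriving at the alcohol instead of the ketone level. In mechanism a neutral cross-coupling replaces an equilibrating condensation. In step economy the chosen plan needs one step from 9 and 15, against a coupling plus at least three further steps and two longer fragment syntheses.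

**Alternative 3:**

- **Cut.** No skeletal bond is cut. The two C–H bonds at C5 and C6 of the lactone A7 are removed, leading back to the flat, commercial 2-pyranone A8.
- **Forward key step.** H2 with Ru(OAc)2(MeO-BIPHEP), a divalent-ruthenium catalyst, would reduce the C5=C6 bond of A8 and create the future C2′ as the S centre of A7.
- **In favour.** Asymmetric hydrogenation of 4-hydroxy-2-pyranones with this catalyst class is established, so on precedent this key step is better than the chosen one. A8 is a bulk chemical. The idea is the same as in the chosen plan, flatten then hydrogenate, applied where the substrate offers the metal a β-keto-lactone handle.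
- **Against here.** It creates only C2′, the one stereocentre that costs nothing when bought as 11. The carbonyl carbon of A7 must become C6′, which means C–C bond formation at a lactone carbonyl with the acidic 4-hydroxyl masked, then dehydration; this is probably three or more steps to 15, against two from 11. The diad is left untouched.
- **Comparison.** In structure it addresses ring C only. In mechanism it is a chelation-assisted hydrogenation of a trisubstituted, functionalised olefin, against a non-chelating hydrogenation of a tetrasubstituted one. For the reliability of C2′ the two plans are equal. In step economy it is worse for ring C and neutral for the rest.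

Key step: step 5

Assumption: 9 is drawn as the cyclic lactol (both C1 epimers); its ring–chain tautomers are treated as the same compound, since all should deliver the same carbon to step 10.

## Route

Step 1
Reactants: 1 4-methylresorcinol (4-methylbenzene-1,3-diol)
Product: 2 2,4-dihydroxy-5-methylbenzoic acid
Conditions: KHCO3 (4 equiv), H2O, CO2 (1 atm), 100 °C; then aq. HCl
Reagents that add atoms: carbon dioxide, O=C=O
Why: Kolbe–Schmitt carboxylation: the resorcinolate is attacked by CO2 at C6, ortho to one hydroxyl and para to the other, whereas C2 is flanked on both sides and C5 is meta to both oxygens; the chelated salicylate-type product favours this isomer under equilibrating conditions.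

Step 2
Reactants: 2 2,4-dihydroxy-5-methylbenzoic acid
Product: 3 benzyl 2,4-bis(benzyloxy)-5-methylbenzoate
Conditions: BnBr (3.5 equiv), K2CO3 (4 equiv), DMF, 60 °C
Reagents that add atoms: benzyl bromide, BrCc1ccccc1
Why: Williamson O-alkylation: K2CO3 in DMF deprotonates the acid and both phenols, warming is needed only for the hydrogen-bonded 2-hydroxyl, and exhaustive benzylation avoids any need for selectivity.

Step 3
Reactants: 3 benzyl 2,4-bis(benzyloxy)-5-methylbenzoate
Product: 4 2,4-bis(benzyloxy)-5-methylbenzoic acid
Conditions: KOH (3 equiv), THF/MeOH/H2O, 60 °C; then aq. HCl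
Reagents that add atoms: potassium hydroxide, [K+].[OH-]
Why: Saponification: hydroxide cleaves the benzyl ester by acyl substitution, whereas aryl benzyl ethers are inert to aqueous base.

Step 4
Reactants: 4 2,4-bis(benzyloxy)-5-methylbenzoic acid; 5 but-2-yne
Product: 6 6,8-bis(benzyloxy)-3,4,5-trimethyl-1H-isochromen-1-one
Conditions: [Cp*RhCl2]2 (2.5 mol%), Cu(OAc)2·H2O (2.1 equiv), 5 (3 equiv), DMF, 110 °C, sealed vessel
Reagents that add atoms: none
Why: Oxidative annulation of a benzoic acid with an internal alkyne under trivalent-rhodium catalysis: carboxylate-assisted metalation at C6 (the only ortho C–H), insertion of 5 into the Rh–aryl bond and C–O reductive elimination close the pyranone, and Cu(OAc)2 returns monovalent rhodium to the trivalent state; the symmetric alkyne leaves no regiochemical question and the benzyl ethers are spectators.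

Step 5
Reactants: 6 6,8-bis(benzyloxy)-3,4,5-trimethyl-1H-isochromen-1-one
Product: 7 (3R,4R)-6,8-bis(benzyloxy)-3,4,5-trimethylisochroman-1-one
Conditions: H2 (50 bar), [Ir(cod)(L*)]BArF (2 mol%; L* = (S)-tBu-PHOX or its antipode; BArF = B[3,5-(CF3)2C6H3]4), CH2Cl2, 25–40 °C
Reagents that add atoms: none
Why: Proposed new method: the cationic monovalent-iridium precatalyst is expected to shed cyclooctadiene under H2 and bind the C3=C4 bond of 6 at an iridium dihydride, after which migratory insertion and C–H reductive elimination hand both hydrogens to the same face of the olefin; the closest known reaction types are the iridium–P,N-catalysed asymmetric hydrogenation of unfunctionalised tetrasubstituted olefins and the iridium- or ruthenium-catalysed asymmetric hydrogenation of 3-monosubstituted isocoumarins, but a 3,4-dialkyl isocoumarin lies outside both. No ring is closed. C3 and C4 are created together: their cis relationship follows from the suprafacial delivery, and their absolute configuration from the ligand, which must direct H2 to the C3-Si/C4-Si face to give (3R,4R). Because 6 is achiral and flat, the ligand is the only stereochemical variable, and the hand that leads to 7 has to be fixed in a first screen of both antipodes. The peri clash between the C4 and C5 methyl groups twists the olefin out of the arene plane, which should weaken the conjugation that stabilises the enol lactone and add strain relief to the driving force. The step needs chemoselectivity for the olefin over the arenes and benzyl ethers, which a homogeneous iridium hydride should secure because it neither hydrogenolyses O-benzyl groups nor reduces benzenoid rings, and the lactone carbonyl, held anti to the olefin within the ring, cannot chelate the metal.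

Step 6
Reactants: 7 (3R,4R)-6,8-bis(benzyloxy)-3,4,5-trimethylisochroman-1-one
Product: 8 (3R,4R)-6,8-dihydroxy-3,4,5-trimethylisochroman-1-one
Conditions: H2 (1 atm), Pd/C (10 wt% Pd, 5 mol%), EtOAc/MeOH, 23 °C
Reagents that add atoms: none
Why: Hydrogenolysis of aryl benzyl ethers over Pd/C under neutral conditions; the lactone C3–O bond is not benzylic and C4 has no activating carbonyl, so both stereocentres and the ring should pass unchanged.

Step 7
Reactants: 8 (3R,4R)-6,8-dihydroxy-3,4,5-trimethylisochroman-1-one
Product: 9 (3R,4R)-3,4,5-trimethylisochromane-1,6,8-triol (lactol, both C1 epimers)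
Conditions: i-Bu2AlH (4 equiv), THF, −78 °C; MeOH, then aq. KNaC4H4O6 (potassium sodium tartrate), 0 °C
Reagents that add atoms: none
Why: Partial reduction of a lactone to the lactol: two equivalents of i-Bu2AlH are consumed by the phenols, a further one adds hydride to the carbonyl, and the tetrahedral aluminium alkoxide should persist at −78 °C until the quench; the stereocentres are not involved.

Step 8
Reactants: 10 methyl acetoacetate (methyl 3-oxobutanoate); 11 ethyl (S)-3-hydroxybutanoate
Product: 13 methyl (7S)-7-hydroxy-3,5-dioxooctanoate, via dilithium dianion of methyl acetoacetate 12 (not isolated)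
Conditions: 10 (3.2 equiv), LiN(i-Pr)2 (6.4 equiv), THF, −78 → 0 °C; then 11, −40 → 0 °C; aq. HCl
Reagents that add atoms: none
Why: Claisen-type acylation of a β-keto ester dianion: the terminal carbon of 12 attacks the ester carbonyl of 11 and ethoxide leaves; the excess of 12 takes up the hydroxyl proton and the acidic product, and the stereocentre, β to the carbonyl and bearing an alkoxide that cannot leave, is untouched.

Step 9
Reactants: 13 methyl (7S)-7-hydroxy-3,5-dioxooctanoate
Product: 15 methyl 2-[(2S)-2-methyl-4-oxo-3,4-dihydro-2H-pyran-6-yl]acetate, via cyclic hemiketal 14 (not isolated)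
Conditions: TsOH·H2O (10 mol%), MgSO4, CH2Cl2, 23 °C
Reagents that add atoms: none
Why: Acid-catalysed cyclodehydration of a δ-hydroxy β-diketone: the hydroxyl adds to the C3 ketone (6-exo-trig) to give 14, which loses water to the vinylogous ester; the C7–O bond is never broken, so the S configuration is retained, and the ester is a poorer electrophile than the ketone, so 2-pyranone formation should not compete.

Step 10
Reactants: 9 (3R,4R)-3,4,5-trimethylisochromane-1,6,8-triol; 15 methyl 2-[(2S)-2-methyl-4-oxo-3,4-dihydro-2H-pyran-6-yl]acetate
Product: 17 7-hydroxy-5-[(2R,3R)-3-hydroxybutan-2-yl]-6-methyl-3-[(2S)-2-methyl-4-oxo-3,4-dihydro-2H-pyran-6-yl]-2H-chromen-2-one (the target), via open-chain Knoevenagel ester 16 (not isolated)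
Conditions: piperidine (20 mol%), AcOH (20 mol%), MeCN, 3 Å molecular sieves, 23 → 45 °C
Reagents that add atoms: none
Why: Knoevenagel condensation followed by lactonisation (coumarin synthesis): the amine opens 9 through its aldehyde tautomer as an iminium ion, the methylene of 15 (α to the ester and vinylogous to the ketone) adds and amine is lost to give 16, and the phenol ortho to the new double bond closes ring B on the ester with loss of methanol; lactol opening, double-bond isomerisation and oxa-Michael reclosure by the Cb hydroxyl are reversible whereas coumarin formation is not, and the buffered catalyst should spare C2′.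

## Compound list

1 | 4-methylresorcinol (4-methylbenzene-1,3-diol) | Cc1ccc(O)cc1O | starting material
2 | 2,4-dihydroxy-5-methylbenzoic acid | Cc1cc(C(=O)O)c(O)cc1O | intermediate
3 | benzyl 2,4-bis(benzyloxy)-5-methylbenzoate | Cc1cc(C(=O)OCc2ccccc2)c(OCc2ccccc2)cc1OCc1ccccc1 | intermediate
4 | 2,4-bis(benzyloxy)-5-methylbenzoic acid | Cc1cc(C(=O)O)c(OCc2ccccc2)cc1OCc1ccccc1 | intermediate
5 | but-2-yne | CC#CC | starting material
6 | 6,8-bis(benzyloxy)-3,4,5-trimethyl-1H-isochromen-1-one | Cc1c(OCc2ccccc2)cc(OCc2ccccc2)c2c1c(C)c(C)oc2=O | intermediate
7 | (3R,4R)-6,8-bis(benzyloxy)-3,4,5-trimethylisochroman-1-one | Cc1c(OCc2ccccc2)cc(OCc2ccccc2)c(C2=O)c1[C@@H](C)[C@@H](C)O2 | intermediate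
8 | (3R,4R)-6,8-dihydroxy-3,4,5-trimethylisochroman-1-one | Cc1c(O)cc(O)c(C2=O)c1[C@@H](C)[C@@H](C)O2 | intermediate
9 | (3R,4R)-3,4,5-trimethylisochromane-1,6,8-triol (lactol, both C1 epimers) | Cc1c(O)cc(O)c(C2O)c1[C@@H](C)[C@@H](C)O2 | intermediate
10 | methyl acetoacetate (methyl 3-oxobutanoate) | COC(=O)CC(C)=O | starting material
11 | ethyl (S)-3-hydroxybutanoate | CCOC(=O)C[C@H](C)O | starting material
12 | dilithium dianion of methyl acetoacetate (deprotonated at C2 and C4) | [Li+].[Li+].COC(=O)[CH-]C(=O)[CH2-] | intermediate (not isolated)
13 | methyl (7S)-7-hydroxy-3,5-dioxooctanoate | COC(=O)CC(=O)CC(=O)C[C@H](C)O | intermediate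
14 | methyl 2-[(6S)-2-hydroxy-6-methyl-4-oxooxan-2-yl]acetate (cyclic hemiketal, both C2 epimers) | COC(=O)CC1(O)CC(=O)C[C@H](C)O1 | intermediate (not isolated)
15 | methyl 2-[(2S)-2-methyl-4-oxo-3,4-dihydro-2H-pyran-6-yl]acetate | COC(=O)CC1=CC(=O)C[C@H](C)O1 | intermediate
16 | methyl (2Z)-3-{2,4-dihydroxy-6-[(2R,3R)-3-hydroxybutan-2-yl]-5-methylphenyl}-2-[(2S)-2-methyl-4-oxo-3,4-dihydro-2H-pyran-6-yl]prop-2-enoate | COC(=O)/C(=C\c1c(O)cc(O)c(C)c1[C@@H](C)[C@@H](C)O)C1=CC(=O)C[C@H](C)O1 | intermediate (not isolated)
17 | 7-hydroxy-5-[(2R,3R)-3-hydroxybutan-2-yl]-6-methyl-3-[(2S)-2-methyl-4-oxo-3,4-dihydro-2H-pyran-6-yl]-2H-chromen-2-one | Cc1c(O)cc2oc(=O)c(C3=CC(=O)C[C@H](C)O3)cc2c1[C@@H](C)[C@@H](C)O | target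

## Step count and least certain steps

Total step count: 10. Longest linear sequence: 8 steps (steps 1–7 and 10); steps 8 and 9 form the second branch.

**Step 5 (key step, proposed new method).** The most likely failure is a lack of turnover at the crowded tetrasubstituted enol-lactone double bond, or insufficient discrimination between its two faces. The olefin carries four substituents and a peri methyl group, and nothing in it can anchor the catalyst. A second, smaller risk is acid-promoted side reaction caused by the acidic iridium hydrides. The fallback uses known chemistry, sets out from 6 and returns at 8. 6 would be hydrogenated over Pd/C (H2, 30 bar, EtOAc/AcOH, 50 °C). This heterogeneous syn addition also cleaves both benzyl ethers and should give racemic cis-6,8-dihydroxy-3,4,5-trimethylisochroman-1-one F1. The enantiomers would then be separated by preparative chromatography on a chiral stationary phase (cellulose tris(3,5-dimethylphenylcarbamate), CO2/MeOH). 8 is kept and (3S,4S)-6,8-dihydroxy-3,4,5-trimethylisochroman-1-one F2 is set aside, at the price of half the material.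

**Step 4.** The most likely failure is slow carboxylate-directed metalation at the C–H flanked by the carboxylate and the methyl group, with protodecarboxylation of the electron-rich acid taking over at 110 °C. The fallback builds the arene around the carbon substituents instead. It sets out from 10 and returns at 6.

- Michael addition of 10 to ethyl (E)-2-methylpent-2-enoate and Dieckmann closure in the same pot (NaOMe, MeOH, reflux) should give methyl 6-ethyl-5-methyl-2,4-dioxocyclohexane-1-carboxylate F3 as a mixture of stereoisomers.
- Dehydrogenation (Pd/C, mesitylene, reflux) should give methyl 6-ethyl-2,4-dihydroxy-5-methylbenzoate F4.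
- Benzylation (BnBr, K2CO3, DMF) should give methyl 2,4-bis(benzyloxy)-6-ethyl-5-methylbenzoate F5.
- Lateral lithiation of the ethyl group (LiN(i-Pr)2, THF, −78 °C) and acylation with N-methoxy-N-methylacetamide should give methyl 2,4-bis(benzyloxy)-5-methyl-6-(3-oxobutan-2-yl)benzoate F6.
- The enol of F6 should lactonise onto the ester (TsOH, toluene, reflux) to 6.

**Step 7.** The most likely failure is over-reduction. The aluminium hemiacetal may collapse early, assisted by the para phenoxide, so that the C1 oxygen is lost and a second hydride is transferred. The opposite failure is incomplete reduction, because the chelated ortho phenoxide deactivates the carbonyl. The fallback masks the phenols, sets out from 8 and returns at 9. Silylation (TBSCl, imidazole, DMF) should give (3R,4R)-6,8-bis(tert-butyldimethylsilyloxy)-3,4,5-trimethylisochroman-1-one F7. Reduction (i-Bu2AlH, 1.2 equiv, CH2Cl2, −78 °C) should give (3R,4R)-6,8-bis(tert-butyldimethylsilyloxy)-3,4,5-trimethylisochroman-1-ol F8. Buffered fluoride (Bu4NF, AcOH, THF, 0 °C) should then release 9.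

**Step 10.** The most likely failure is erosion of configuration at C2′, through reversible retro-oxa-Michael opening of ring C or amine addition at C6′. The reaction may also stall at the reversible oxa-Michael adduct of the Cb hydroxyl. The fallback closes ring C last and under acid. It sets out from 9 and 13 and returns at 17. Condensation of 9 with the more acidic C2 methylene of 13 (piperidinium acetate, MeCN, 23 °C) should give 7-hydroxy-5-[(2R,3R)-3-hydroxybutan-2-yl]-3-[(5S)-5-hydroxy-3-oxohexanoyl]-6-methyl-2H-chromen-2-one F9. Cyclodehydration (TsOH·H2O, CH2Cl2, 23 °C) should convert F9 into 17 in the manner of step 9.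

**Step 8.** The most likely failure is proton transfer in place of acylation: 12 may deprotonate the α-position of the lithium alkoxide of 11, so that conversion stalls. The fallback uses a protected, non-enolising acyl donor, sets out from 11 and returns at 13.

- Amidation (MeNHOMe·HCl, i-PrMgCl, THF, −20 °C) should give (S)-3-hydroxy-N-methoxy-N-methylbutanamide F10.
- Silylation (TBSCl, imidazole) should give (S)-3-(tert-butyldimethylsilyloxy)-N-methoxy-N-methylbutanamide F11.
- Acylation of 12 (2.2 equiv, THF, −78 → 0 °C) should give methyl (7S)-7-(tert-butyldimethylsilyloxy)-3,5-dioxooctanoate F12.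
- Aqueous HF in MeCN should remove the silyl group to give 13, which under the same acid should go on to 15 as in step 9.

## Further compounds

F1 | step 5 | racemic cis-6,8-dihydroxy-3,4,5-trimethylisochroman-1-one (1:1 mixture of 8 and its enantiomer) | Cc1c(O)cc(O)c(C2=O)c1[C@@H](C)[C@@H](C)O2.Cc1c(O)cc(O)c(C2=O)c1[C@H](C)[C@H](C)O2
F2 | step 5 | (3S,4S)-6,8-dihydroxy-3,4,5-trimethylisochroman-1-one | Cc1c(O)cc(O)c(C2=O)c1[C@H](C)[C@H](C)O2
F3 | step 4 | methyl 6-ethyl-5-methyl-2,4-dioxocyclohexane-1-carboxylate (mixture of stereoisomers) | CCC1C(C)C(=O)CC(=O)C1C(=O)OC
F4 | step 4 | methyl 6-ethyl-2,4-dihydroxy-5-methylbenzoate | CCc1c(C)c(O)cc(O)c1C(=O)OC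
F5 | step 4 | methyl 2,4-bis(benzyloxy)-6-ethyl-5-methylbenzoate | CCc1c(C)c(OCc2ccccc2)cc(OCc2ccccc2)c1C(=O)OC
F6 | step 4 | methyl 2,4-bis(benzyloxy)-5-methyl-6-(3-oxobutan-2-yl)benzoate (racemic) | COC(=O)c1c(OCc2ccccc2)cc(OCc2ccccc2)c(C)c1C(C)C(C)=O
F7 | step 7 | (3R,4R)-6,8-bis(tert-butyldimethylsilyloxy)-3,4,5-trimethylisochroman-1-one | Cc1c(O[Si](C)(C)C(C)(C)C)cc(O[Si](C)(C)C(C)(C)C)c(C2=O)c1[C@@H](C)[C@@H](C)O2
F8 | step 7 | (3R,4R)-6,8-bis(tert-butyldimethylsilyloxy)-3,4,5-trimethylisochroman-1-ol (both C1 epimers) | Cc1c(O[Si](C)(C)C(C)(C)C)cc(O[Si](C)(C)C(C)(C)C)c(C2O)c1[C@@H](C)[C@@H](C)O2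
F9 | step 10 | 7-hydroxy-5-[(2R,3R)-3-hydroxybutan-2-yl]-3-[(5S)-5-hydroxy-3-oxohexanoyl]-6-methyl-2H-chromen-2-one | Cc1c(O)cc2oc(=O)c(C(=O)CC(=O)C[C@H](C)O)cc2c1[C@@H](C)[C@@H](C)O
F10 | step 8 | (S)-3-hydroxy-N-methoxy-N-methylbutanamide | CON(C)C(=O)C[C@H](C)O
F11 | step 8 | (S)-3-(tert-butyldimethylsilyloxy)-N-methoxy-N-methylbutanamide | CON(C)C(=O)C[C@H](C)O[Si](C)(C)C(C)(C)C
F12 | step 8 | methyl (7S)-7-(tert-butyldimethylsilyloxy)-3,5-dioxooctanoate | COC(=O)CC(=O)CC(=O)C[C@H](C)O[Si](C)(C)C(C)(C)C
A1 | alternative 1 | methyl 6-[(2R,3R)-3-(tert-butyldimethylsilyloxy)butan-2-yl]-2,4-dihydroxy-5-methylbenzoate | Cc1c(O)cc(O)c(C(=O)OC)c1[C@@H](C)[C@@H](C)O[Si](C)(C)C(C)(C)C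
A2 | alternative 1 | methyl (4R,5R)-5-(tert-butyldimethylsilyloxy)-4-methylhex-2-ynoate | COC(=O)C#C[C@@H](C)[C@@H](C)O[Si](C)(C)C(C)(C)C
A3 | alternative 1 | 1-methoxy-1,3-bis(trimethylsilyloxy)penta-1,3-diene (mixture of double-bond isomers) | COC(O[Si](C)(C)C)=CC(O[Si](C)(C)C)=CC
A4 | alternative 2 | 7-(tert-butyldimethylsilyloxy)-5-[(2R,3R)-3-(tert-butyldimethylsilyloxy)butan-2-yl]-6-methyl-3-[(2S,4R)-2-methyl-4-(triisopropylsilyloxy)-3,4-dihydro-2H-pyran-6-yl]-2H-chromen-2-one | Cc1c(O[Si](C)(C)C(C)(C)C)cc2oc(=O)c(C3=C[C@H](O[Si](C(C)C)(C(C)C)C(C)C)C[C@H](C)O3)cc2c1[C@@H](C)[C@@H](C)O[Si](C)(C)C(C)(C)C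
A5 | alternative 2 | tributyl[(2S,4R)-2-methyl-4-(triisopropylsilyloxy)-3,4-dihydro-2H-pyran-6-yl]stannane | CCCC[Sn](CCCC)(CCCC)C1=C[C@H](O[Si](C(C)C)(C(C)C)C(C)C)C[C@H](C)O1
A6 | alternative 2 | 3-bromo-7-(tert-butyldimethylsilyloxy)-5-[(2R,3R)-3-(tert-butyldimethylsilyloxy)butan-2-yl]-6-methyl-2H-chromen-2-one | Cc1c(O[Si](C)(C)C(C)(C)C)cc2oc(=O)c(Br)cc2c1[C@@H](C)[C@@H](C)O[Si](C)(C)C(C)(C)C
A7 | alternative 3 | (6S)-4-hydroxy-6-methyl-5,6-dihydro-2H-pyran-2-one | O=C1C=C(O)C[C@H](C)O1
A8 | alternative 3 | 4-hydroxy-6-methyl-2H-pyran-2-one | Cc1cc(O)cc(=O)o1
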